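(The data were computed for substances that don't exist, and the scatter is random.)

common to all: free catalyst 8.00 × 10⁻⁴ M
- Monday's: substrate 0.400 M; partner 1.20 M
- Saturday's: substrate 0.400 M; partner 0.600 M
- Friday's: substrate 1.20 M; partner 1.20 M
- Thursday's: substrate 0.200 M; partner 2.40 M; time 32 h

- Monday's run (time / h: [target] / M): 1.8: 0.0302; 5.5: 0.0768; 11: 0.1338; 17: 0.1725; 24: 0.2008; 32: 0.2163
- Saturday's run (time / h: [target] / M): 1.8: 0.0268; 5.5: 0.0678; 11: 0.1172; 17: 0.1649; 24: 0.2041; 32: 0.2337
- Friday's run (time / h: [target] / M): 1.8: 0.0626; 5.5: 0.1607; 11: 0.2781; 17: 0.3740; 24: 0.4520; 32: 0.5148

(readings scatter by 0.002 M)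

* apparent order in [substrate] of the starting rate, round the charge of the Monday's run (the rate where two percent of its substrate have turned into target) (one fixed amount of target, the same in the runs compared)
* apparent order in [partner] of the starting rate, round the charge of the Monday's run (the rate where two percent of its substrate have turned into target)
* target in the Thursday's run at 32 h, as a share of the substrate charged

- Overall: substrate + partner -> target, with free catalyst as catalyst.
- Constant volume, constant temperature.
- A reading of a species includes what of it is bound.
- "The second partner" is partner.
- An order is taken over about fifteen percent of the charge, up and down.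

- If a curve flattens early, suspect that something eats the target: Monday's run reaches only 0.2163 M from 0.400 M of substrate, while Saturday's run, with half the partner, passes it between 17 h and 24 h and ends higher, at 0.2337 M.
- Take the catalyst cycle as steady, so target forms at m·[substrate], where m is the share of remaining substrate turned per hour. Monday's first reading gives m = 0.0419 h⁻¹. Saturday's first reading is 0.887 of Monday's, so carry one m.
- Read Monday's last gap at its midpoint, 28.0 h. Substrate left is 0.124 M, so target forms at 0.00518 M h⁻¹, yet the readings rise at 0.00194 M h⁻¹. The difference, 0.00325 M h⁻¹, is target lost.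
- Suppose partner does the eating, one for one. Monday's target is then 0.209 M and its partner 0.856 M. This gives the drain constant κ, the share of target lost per hour for each mole per litre of partner: κ = 0.0182 M⁻¹ h⁻¹.
- Apply κ to Saturday's run: even at its full partner charge, it loses at most 0.00239 M h⁻¹, less than Monday's 0.00325 M h⁻¹, and that is why it ends higher.
- Thursday's partner far exceeds its substrate, so the drain is pseudo-first-order. Take partner as about 2.20 M, which gives d = κ·[partner] = 0.0400 h⁻¹.
- With S₀ the substrate charge and t the time, made-then-lost target is S₀·m/(m−d)·(e^(−dt) − e^(−mt)). At 32 h this gives 0.0723 M, or 36.2 % of the charge.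
- The forecast gives orders of 0.76 in substrate and 0.18 in partner, and 35 % for Thursday's run, a share slightly below this reckoning, holding that “partner seems to kill the catalyst”.

    free catalyst + substrate → catalyst-substrate complex (68.76 M⁻¹ h⁻¹)
    catalyst-substrate complex + partner → target + free catalyst (78.12 M⁻¹ h⁻¹)
    target + partner → side product (0.01850 M⁻¹ h⁻¹)
    free catalyst + substrate → spent catalyst + substrate (0.02124 M⁻¹ h⁻¹)

- The flask gives orders of 0.80 in substrate and 0.22 in partner, and 37.5 % for Thursday's run. Turning free catalyst into spent catalyst makes no difference to that share. Thursday's run therefore holds 0.0750 M of target at 32 h, and κ at 2.20 M of partner takes 0.00300 M h⁻¹ from it.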